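## Structural features

Target 28 is a dimeric acylphloroglucinol. Two 5,7-dihydroxy-2,2-dimethylchroman units (ring A and ring B, each fused to its own dihydropyran ring) are joined through their C6 atoms by one sp3 methine, which also carries a 5-methylhexyl chain (C1'–C5' and two methyls). Ring A bears an (R)-2-methylbutanoyl group at C8 and ring B an isobutyryl group at C8. In everything else the two aryl groups are constitutionally identical, so the methine is a stereocentre only because of a methyl/ethyl difference far out in the acyl groups. The two stereocentres (methine and acyl α-carbon) are separated by ring A and cannot control each other, and the two diastereomers would be practically inseparable, so each centre must be set on its own with high fidelity. Fragile elements are the α-stereocentre beside the aryl ketone (enolisation), the diarylmethine flanked by four ortho oxygens (acid-induced retro-Friedel–Crafts cleavage, which would also racemise it), the tertiary alkyl aryl ethers of the pyran rings (strong Lewis acids) and the free polyphenols (oxidation). The real difficulty is twofold: telling two near-identical, heavily ortho-substituted arenes apart at a congested carbon, and placing two different acyl groups on two C8 positions of equal nucleophilicity. The key step exploits the sequence O5(ring A)–C5–C6–CH(methine)–C1'. Together with C2' these atoms close a six-membered lactone, a coumarin in which the methine is C4, C1' is C3, C2' is C2 and O5 is O1. Ring A then lies flat in the coumarin, ring B stands as a perpendicular 4-aryl group, hydride addition to C4 creates the stereocentre, and the lactone marks O5 and C2' for the later acyl and chain chemistry.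

## Logic of the disconnections

28 ⇒ 27. The four phenolic O–benzyl bonds are cut (protecting groups put back). Benzyl is the one group that survives every earlier step and leaves under neutral hydrogenolysis. The gain is that 27 has no free phenol, so the rings stay distinguishable and the methine is less prone to ionisation. The demand is that hydrogenolysis spares two aryl ketones and the acyl α-stereocentre.

27 ⇒ 24 + 25. The ring A C8–C(acyl) bond is cut. The epimerisable acyl group is brought in last, on the only unsubstituted electron-rich aromatic carbon left in 24, so the site is fixed by structure and not by selectivity. The gain is that the α-stereocentre never meets a base, a hydride or an organometallic. The demand is an acylium source that neither racemises the acid nor exposes the methine to strong acid for long.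

24 ⇒ 22 (through 23). The O5–benzyl bond of ring A is cut and replaced by an O5–acetyl bond. In a bis(trialkoxyarene) the two C8 positions would be equally reactive, whereas an acetoxy group para to C8 of ring A makes that ring much the poorer nucleophile. The gain is that site selection becomes a large electronic bias. The demand is an acetate that survives the acylation and is then exchanged for benzyl without touching the ketone.

22 ⇒ 21. The ring B C8–C(acyl) bond is cut. The isobutyryl group has no stereocentre and can go in first, under the mildest Friedel–Crafts conditions, while ring A is deactivated. The demand is that acylation stops at ring B. Acylating ring A directly after lactone opening would not be site-selective, because acylium released from an O5 ester would be taken up by the more electron-rich ring B.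

21 ⇒ 20 ⇒ 15 + 17 (17 from 16). The C2'–C3' bond is cut (as the C=C of an olefination) and the acetyl–O5 bond is traced back to the phenoxide released on ring opening. C2' is the lactol carbon, and the remaining five carbons come from a primary alkyl halide. The gain is that the chain is completed by one C–C bond, and the only oxygen that distinguishes ring A is capped in the same operation. The demand is that alkene saturation leaves every benzyl ether in place.

15 ⇒ 14. The oxidation level at C2 is adjusted (lactol from lactone). The demand is partial reduction without ring-opening over-reduction.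

14 ⇒ 13. The C4–H bond is cut. This is the stereo-defining disconnection: the sp3 methine becomes the β-carbon of a planar unsaturated lactone in which ring A and ring B differ strongly in shape and electronics. The gain is that the stereo-problem reduces to face selection on a rigid alkene by a chiral hydride. The demand is that a bulky chiral catalyst reaches a β-carbon flanked by three ortho benzyloxy groups.

13 ⇒ 12. The C4–C4a bond (C6 of ring A to the alkyne β-carbon) is cut. An intramolecular hydroarylation forms the most hindered C–C bond within a six-membered transition state, under neutral conditions that benzyl ethers tolerate. The only free position ortho to the ester oxygen is C6, so the ring fusion is unambiguous.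

12 ⇒ 11 + 6. The ester C–O bond is cut. The two halves of the molecule are the same chroman phenol at two stages of elaboration, which makes the route convergent on one building block.

11 ⇒ 9 ⇒ 8 ⇒ 7 ⇒ 6. Cut in turn are the alkyne–CO2H bond, the alkyne carbon (one-carbon homologation of an aldehyde), the O5–benzyl bond and the C6–CHO bond. The formyl group is introduced by a phenol-directed ortho-formylation. This is the step that decides C6 against C8 in ring B, because C6 is the only free ortho position of 6.

6 ⇒ 4 ⇒ 3 ⇒ 1 + 2. Cut are the C4 carbonyl oxygen (put back), the O7–benzyl bond, and the aryl–C4 and O1–C2 bonds. The C4 carbonyl is carried temporarily because its hydrogen bond to the 5-OH makes mono-benzylation at O7 regiospecific. The symmetry of 1 makes the annulation with 2 unambiguous.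

## Other disconnections considered

Alternative 1: The cut is the bond between C6 of ring B and the methine. In the forward sense the secondary allyl aryl ether A2 would be heated. A [3,3] shift through a chair would break the O5–C bond of ring B, form the C6–methine bond and pass the configuration of the carbinol carbon on to the methine, giving A1 with an (E)-alkene. Alkene saturation and acetate removal would then finish the synthesis.
- In favour: the most hindered C–C bond would form intramolecularly, without metal or acid. The shift is ortho-specific, since C6 is the only free ortho position and C8 is blocked. Both acyl groups would already be in place, so no Friedel–Crafts chemistry on the assembled dimer is needed. On this last point the alternative is better than the chosen plan, which must engineer two site-selective acylations after the stereocentre exists.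
- Against: A2 is a secondary, γ-aryl-substituted allyl ether of a hindered phenol. Making it (SN2 against SN2' etherification) and rearranging it both compete with ionisation to an allyl cation–phenoxide pair, which would erode the 1,3-transfer. Fidelity also rests on one chair and on pure alkene geometry. The (R)-acyl centre must survive prolonged heating. The enantioenriched allylic alcohol and two separately acylated chromans (with their own C6/C8 regiochemistry) must be made first.
- Comparison: structurally both plans tie O5 of one ring to the methine region to break the near-symmetry. Mechanistically the alternative needs two stereo-events (create the carbinol, then transfer it) where the chosen plan needs one catalytic event of a known class. In steps after the key step the alternative is shorter; over the whole route the count should be about equal.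

Alternative 2: The cut removes three bonds of ring B (C6–C7, C5–C4a, C7–C8). In the forward sense the propargylic siloxyalkyne A4 and the pyran-fused cyclobutenone A5 would be heated. Ring opening of A5 to a vinylketene, [2+2] addition to the alkyne, a second 4π opening and a 6π closure would build ring B around the existing stereocentre and give A3.
- In favour: the stereocentre would be made while its substituents are an arene and an alkyne, constitutionally different groups. This is equal in idea to the lactone device of the chosen plan and arguably a cleaner difference. The cascade does not touch the stereocentre. Ring B would emerge with O5 silylated and O7 free next to C8, a built-in handle for ortho-acylation. On this point, and in bond-forming power per step (three C–C bonds and one ring), the alternative is better than the chosen plan.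
- Against: the alkyne of A4 carries a very bulky propargylic carbon, which should slow the [2+2] step. A5 is a strained enol-ether cyclobutenone needing its own multistep synthesis. The siloxyalkyne is moisture-sensitive and comes from an ester or alkyne by several steps. The enantioselective construction of the aryl/alkyl/alkynyl methine of A4 is left unsolved and simply moves the main risk to earlier steps. Two acylations and two kinds of deprotection still follow.
- Comparison: it is more convergent and mechanistically elegant, but the two partners should cost more steps than 12, and the key stereo-event has less precedent than hydride addition to a coumarin.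

Alternative 3: The cut is the O7–acyl bond on one of two enantiotopic rings. In the forward sense the prochiral tetraphenol A7 would be treated with anhydride A8 and a chiral nucleophilic acyl-transfer catalyst (an isothiourea or a histidine-containing peptide). Acylation of O7 on one ring would turn the methine into a stereocentre and give A6. An O7→C8 acyl shift and isobutyrylation of the other ring would follow.
- In favour: A7 is symmetric and should be available in very few steps from two identical chroman-diol units and one aliphatic aldehyde. One operation would set the methine and bring in the chiral acyl group, with no protecting groups at all. In step count and atom economy this alternative is clearly better than the chosen plan.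
- Against: the two rings are distinguished only by H against an alkyl chain at a carbon several bonds from the reacting oxygen. Each ring offers two hydroxyls, so site selection within a ring is needed on top of ring selection. The acyl donor is itself chiral, so matched and mismatched pairings arise. Every wrong acylation gives a diastereomer that could not realistically be removed. The later Fries-type shift and Lewis-acid acylation would run on free polyphenols, where the diarylmethine is most acid-labile. Assembly of A7 also needs C6-over-C8 control.
- Comparison: structurally it uses the near-symmetry and does not fight it. Mechanistically its selectivity rests on remote recognition of a weakly biased prochiral centre, far less predictable than face selection on the rigid, desymmetrised coumarin 13.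

Key step: step 10

Assumption: the (R)-antipode of DTBM-SEGPHOS is taken to deliver hydride to the C4 face that gives (4R)-14, by analogy with simpler 4-arylcoumarins; if the sense of induction were opposite, the (S)-ligand would be used and nothing else would change.

Remark: the CIP descriptor of the methine alternates along the route (R in 14, 15, 20, 21, 27 and 28; S in 19, 22, 23 and 24) only because the priorities of ring A and ring B change with their substituents; none of its four bonds is touched after step 10.

## Route

Step 1
Reactants: 1 phloroglucinol; 2 3-methylbut-2-enoic acid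
Product: 3 5,7-dihydroxy-2,2-dimethylchroman-4-one
Conditions: P2O5/MeSO3H (1:10 w/w), 70 °C
Reagents that add atoms: none
Why: Friedel–Crafts acylation of the symmetric triphenol followed by intramolecular oxa-Michael addition of an ortho hydroxyl to the enone closes the 2,2-dimethylchromanone; the threefold symmetry of 1 allows only one product.

Step 2
Reactants: 3
Product: 4 7-(benzyloxy)-5-hydroxy-2,2-dimethylchroman-4-one
Conditions: BnBr (1.05 equiv), K2CO3, acetone, reflux
Reagents that add atoms: benzyl bromide, BrCc1ccccc1
Why: Williamson etherification; the 5-OH is held in a hydrogen bond to the C4 carbonyl and is far less nucleophilic, so only the 7-OH should be alkylated, which fixes the oxygen pattern of both ring A and ring B.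

Step 3
Reactants: 4
Product: 6 7-(benzyloxy)-2,2-dimethylchroman-5-ol, via aryl ethyl carbonate 5 (not isolated)
Conditions: ClCO2Et, Et3N, THF, 0 °C; then NaBH4, H2O, 0 °C → rt
Reagents that add atoms: none
Why: Reductive deoxygenation of an ortho-hydroxyaryl ketone through its carbonate: borohydride reduces C4=O, the alkoxide takes over the carbonate, ethyl carbonate is expelled to give an ortho-quinone methide and a second hydride adds at C4; the benzyl ether is not affected.

Step 4
Reactants: 6
Product: 7 7-(benzyloxy)-5-hydroxy-2,2-dimethylchroman-6-carbaldehyde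
Conditions: (CH2O)n, MgCl2, Et3N, MeCN, reflux
Reagents that add atoms: paraformaldehyde (formaldehyde), C=O
Why: Magnesium-mediated ortho-formylation of a phenol (Casnati–Skattebøl): the magnesium phenoxide delivers formaldehyde to the ortho carbon only and a second formaldehyde oxidises the benzylic alcohol; C6 is the single free ortho position, so the C6/C8 question of ring B is settled here.

Step 5
Reactants: 7
Product: 8 5,7-bis(benzyloxy)-2,2-dimethylchroman-6-carbaldehyde
Conditions: BnBr, K2CO3, DMF, 60 °C
Reagents that add atoms: benzyl bromide, BrCc1ccccc1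
Why: Williamson etherification of the chelated salicylaldehyde hydroxyl, which needs a dipolar solvent and mild heating but has no competing site.

Step 6
Reactants: 8
Product: 9 5,7-bis(benzyloxy)-6-ethynyl-2,2-dimethylchroman
Conditions: MeC(O)C(N2)P(O)(OMe)2, K2CO3, MeOH–THF, rt
Reagents that add atoms: dimethyl (1-diazo-2-oxopropyl)phosphonate, COP(=O)(OC)C(=[N+]=[N-])C(C)=O
Why: Seyferth–Gilbert homologation in the Ohira–Bestmann variant: methanolysis frees the diazomethylphosphonate anion, which adds to the aldehyde, loses dimethyl phosphate and then N2, and the alkylidene carbene rearranges to the terminal alkyne under conditions mild enough for a hindered, electron-rich aldehyde.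

Step 7
Reactants: 9
Product: 11 3-[5,7-bis(benzyloxy)-2,2-dimethylchroman-6-yl]prop-2-ynoic acid, via lithium acetylide 10 (not isolated)
Conditions: n-BuLi (1.05 equiv), THF, −78 °C; then CO2; aq. HCl
Reagents that add atoms: carbon dioxide, O=C=O
Why: Deprotonation of the terminal alkyne is much faster than benzylic lithiation of the ethers at −78 °C with one equivalent of base, and carboxylation of the acetylide gives the arylpropiolic acid, which is used without heating to avoid decarboxylation.

Step 8
Reactants: 11; 6
Product: 12 7-(benzyloxy)-2,2-dimethylchroman-5-yl 3-[5,7-bis(benzyloxy)-2,2-dimethylchroman-6-yl]prop-2-ynoate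
Conditions: DCC, DMAP (10 mol %), CH2Cl2, 0 °C → rt
Reagents that add atoms: none
Why: Steglich esterification of the phenol with the propiolic acid at low temperature, which avoids the acid chloride and conjugate addition to the ynoate; the ester links O5 of ring A to the future C2' carbon.

Step 9
Reactants: 12
Product: 13 5-(benzyloxy)-4-[5,7-bis(benzyloxy)-2,2-dimethylchroman-6-yl]-8,8-dimethyl-9,10-dihydro-2H,8H-pyrano[2,3-f]chromen-2-one
Conditions: [(2-biphenylyl)(t-Bu)2P]Au(NCMe)SbF6 (5 mol %), ClCH2CH2Cl, 25 → 60 °C
Reagents that add atoms: none
Why: Intramolecular hydroarylation of an aryl alkynoate by a cationic monovalent gold complex: π-activation of the alkyne, 6-endo attack of C6 of ring A (the only free position ortho to the ester oxygen, activated by three oxygens) on the β-carbon, rearomatisation and protodeauration give the coumarin under neutral conditions that spare the benzyl ethers.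

Step 10
Reactants: 13
Product: 14 (4R)-5-(benzyloxy)-4-[5,7-bis(benzyloxy)-2,2-dimethylchroman-6-yl]-8,8-dimethyl-3,4,9,10-tetrahydro-2H,8H-pyrano[2,3-f]chromen-2-one
Conditions: Cu(OAc)2·H2O (5 mol %), (R)-DTBM-SEGPHOS (5.5 mol %), HSiMe(OEt)2 (3 equiv), t-BuOH (2 equiv), toluene, 0 °C → rt
Reagents that add atoms: none
Why: Cu(OAc)2 and the hydrosilane give a ligated monovalent copper hydride, L*CuH, which binds the electron-poor C3=C4 bond of 13 and adds across it by syn hydrocupration, hydride going to C4 and copper to C3 as the copper enolate of the lactone. t-BuOH protonates this enolate to release 14 and leaves L*CuOt-Bu, which σ-bond metathesis with HSiMe(OEt)2 turns back into L*CuH. The closest known reaction type is the copper hydride-catalysed asymmetric 1,4-reduction of β,β-disubstituted unsaturated lactones, 4-arylcoumarins included. No ring is closed and no skeletal bond is formed; the only new bond is C4–H. The new stereocentre at C4 is under catalyst control: the C2-symmetric bisphosphine shields one enantiotopic face of the flat coumarin, whose alkene geometry is fixed by the lactone, while ring B stands perpendicular with one benzyloxy group above and one below the plane and so offers no competing bias; the two rotamers about the C4–aryl axis therefore converge on the same (4R) product, whose configuration is that of the methine of 28. The step needs 1,4- over 1,2-selectivity and tolerance of three benzyl ethers: soft hydride transfer from copper to the conjugated position should secure the first, and benzyl ethers are inert to copper hydride. Further reduction of the aryl lactone to lactol 15 would do no harm, since 15 is the next intermediate. The steric load around C4 is the price of the design, and the small hydride nucleophile is the answer to it.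

Step 11
Reactants: 14
Product: 15 (4R)-5-(benzyloxy)-4-[5,7-bis(benzyloxy)-2,2-dimethylchroman-6-yl]-8,8-dimethyl-3,4,9,10-tetrahydro-2H,8H-pyrano[2,3-f]chromen-2-ol (both C2 epimers)
Conditions: i-Bu2AlH (1.2 equiv), toluene–CH2Cl2, −78 °C; aq. potassium sodium tartrate
Reagents that add atoms: none
Why: Partial reduction of an aryl lactone to the lactol through an aluminium lactolate that is stable at −78 °C; C4 is not α to the carbonyl and keeps its configuration, and the new C2 centre is an irrelevant epimer mixture that disappears in step 13.

Step 12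
Reactants: 16 1-bromo-3-methylbutane
Product: 17 (3-methylbutyl)triphenylphosphonium bromide
Conditions: PPh3, toluene, reflux
Reagents that add atoms: triphenylphosphine, c1ccc(cc1)P(c1ccccc1)c1ccccc1
Why: SN2 quaternisation of triphenylphosphine by a primary alkyl bromide.

Step 13
Reactants: 15; 17
Product: 20 7-(benzyloxy)-6-[(1R,3Z)-1-[5,7-bis(benzyloxy)-2,2-dimethylchroman-6-yl]-6-methylhept-3-en-1-yl]-2,2-dimethylchroman-5-yl acetate, via phosphorus ylide 18 (not isolated), via alkenyl phenol 19 (not isolated)
Conditions: 17 (3 equiv), KN(SiMe3)2 (2.9 equiv), THF, 0 °C; 15, 0 °C → rt; then Ac2O, DMAP (cat.), rt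
Reagents that add atoms: acetic anhydride, CC(=O)OC(C)=O
Why: Wittig olefination of the open hydroxy-aldehyde form of the lactol by a non-stabilised ylide joins C2' to C3' (Z-alkene expected, geometry of no consequence); the potassium phenoxide at O5 of ring A released by ring opening is acetylated in the same flask, so the one oxygen that distinguishes ring A becomes an electron-withdrawing ester at once.

Step 14
Reactants: 20
Product: 21 7-(benzyloxy)-6-[(1R)-1-[5,7-bis(benzyloxy)-2,2-dimethylchroman-6-yl]-6-methylheptyl]-2,2-dimethylchroman-5-yl acetate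
Conditions: H2 (1 atm), RhCl(PPh3)3 (5 mol %), benzene–EtOH, rt
Reagents that add atoms: none
Why: Homogeneous hydrogenation of a 1,2-disubstituted alkene by a rhodium catalyst that does not hydrogenolyse benzyl ethers or touch the aryl acetate; the alkene is removed here so that it cannot be acylated or protonated in the next steps.

Step 15
Reactants: 21
Product: 22 7-(benzyloxy)-6-[(1S)-1-[5,7-bis(benzyloxy)-2,2-dimethyl-8-(2-methylpropanoyl)chroman-6-yl]-6-methylheptyl]-2,2-dimethylchroman-5-yl acetate
Conditions: i-PrCO2H (1.5 equiv), (CF3CO)2O (2 equiv), CH2Cl2, 0 °C; then 21, −20 → 0 °C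
Reagents that add atoms: 2-methylpropanoic acid, CC(C)C(=O)O
Why: Friedel–Crafts acylation by the mixed carboxylic–trifluoroacetic anhydride: ring B is a 1,3,5-trialkoxyarene whose only free position is C8, whereas C8 of ring A lies para to an acetoxy group that donates far less than benzyloxy, so in a reaction with a strongly negative ρ+ the acyl group should go to ring B alone. Benzyl ethers, the acetate and the methine should tolerate brief contact with CF3CO2H at or below 0 °C.

Step 16
Reactants: 22
Product: 24 1-[5,7-bis(benzyloxy)-6-[(1S)-1-[5,7-bis(benzyloxy)-2,2-dimethylchroman-6-yl]-6-methylheptyl]-2,2-dimethylchroman-8-yl]-2-methylpropan-1-one, via phenol 23 (not isolated)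
Conditions: NaOMe (1.2 equiv), MeOH–DMF, 0 °C → rt; then BnBr, Bu4NI (cat.), 40 °C
Reagents that add atoms: benzyl bromide, BrCc1ccccc1
Why: Methanolysis of the aryl acetate gives the sodium phenoxide, which is benzylated in the same flask (Williamson etherification); ring A becomes a trialkoxyarene again, ready for acylation under the mildest conditions, and the isobutyryl ketone has no stereocentre to lose to methoxide.

Step 17
Reactants: 24; 25 (R)-2-methylbutanoic acid
Product: 27 (2R)-1-[5,7-bis(benzyloxy)-6-[(1R)-1-[5,7-bis(benzyloxy)-2,2-dimethyl-8-(2-methylpropanoyl)chroman-6-yl]-6-methylheptyl]-2,2-dimethylchroman-8-yl]-2-methylbutan-1-one, via mixed anhydride 26 (not isolated)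
Conditions: 25 (1.5 equiv), (CF3CO)2O (2 equiv), CH2Cl2, 0 °C; then 24, −20 → 0 °C
Reagents that add atoms: none
Why: The same mixed-anhydride Friedel–Crafts acylation, now on ring A, whose C8 is the only unsubstituted electron-rich aromatic carbon left in 24, so the site is fixed by structure. The α-stereocentre comes unchanged from 25 because the acylium donor is formed and consumed without base at low temperature and the product ketone, twisted between two ortho oxygens, enolises only slowly.

Step 18
Reactants: 27
Product: 28 (2R)-1-[6-[(1R)-1-[5,7-dihydroxy-2,2-dimethyl-8-(2-methylpropanoyl)chroman-6-yl]-6-methylheptyl]-5,7-dihydroxy-2,2-dimethylchroman-8-yl]-2-methylbutan-1-one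
Conditions: H2 (1 atm), Pd/C (10 %), EtOAc–EtOH, rt
Reagents that add atoms: none
Why: Hydrogenolysis of four aryl benzyl ethers under neutral conditions; the hindered aryl ketones, the chroman ethers and both stereocentres should not be affected, and no acid or base is present that could cleave the methine or epimerise the acyl group.

## Compound list

1 | phloroglucinol | Oc1cc(O)cc(O)c1 | starting material
2 | 3-methylbut-2-enoic acid | CC(C)=CC(=O)O | starting material
3 | 5,7-dihydroxy-2,2-dimethylchroman-4-one | CC1(C)CC(=O)c2c(O)cc(O)cc2O1 | intermediate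
4 | 7-(benzyloxy)-5-hydroxy-2,2-dimethylchroman-4-one | CC1(C)CC(=O)c2c(O)cc(OCc3ccccc3)cc2O1 | intermediate
5 | 7-(benzyloxy)-2,2-dimethyl-4-oxochroman-5-yl ethyl carbonate (formed in the flask, not isolated) | CCOC(=O)Oc1cc(OCc2ccccc2)cc2OC(C)(C)CC(=O)c12 | intermediate
6 | 7-(benzyloxy)-2,2-dimethylchroman-5-ol | CC1(C)CCc2c(O)cc(OCc3ccccc3)cc2O1 | intermediate
7 | 7-(benzyloxy)-5-hydroxy-2,2-dimethylchroman-6-carbaldehyde | CC1(C)CCc2c(O)c(C=O)c(OCc3ccccc3)cc2O1 | intermediate
8 | 5,7-bis(benzyloxy)-2,2-dimethylchroman-6-carbaldehyde | CC1(C)CCc2c(OCc3ccccc3)c(C=O)c(OCc3ccccc3)cc2O1 | intermediate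
9 | 5,7-bis(benzyloxy)-6-ethynyl-2,2-dimethylchroman | CC1(C)CCc2c(OCc3ccccc3)c(C#C)c(OCc3ccccc3)cc2O1 | intermediate
10 | lithium [5,7-bis(benzyloxy)-2,2-dimethylchroman-6-yl]acetylide (formed in the flask, not isolated) | CC1(C)CCc2c(OCc3ccccc3)c(C#C[Li])c(OCc3ccccc3)cc2O1 | intermediate
11 | 3-[5,7-bis(benzyloxy)-2,2-dimethylchroman-6-yl]prop-2-ynoic acid | CC1(C)CCc2c(OCc3ccccc3)c(C#CC(=O)O)c(OCc3ccccc3)cc2O1 | intermediate
12 | 7-(benzyloxy)-2,2-dimethylchroman-5-yl 3-[5,7-bis(benzyloxy)-2,2-dimethylchroman-6-yl]prop-2-ynoate | CC1(C)CCc2c(OCc3ccccc3)c(C#CC(=O)Oc3cc(OCc4ccccc4)cc4OC(C)(C)CCc34)c(OCc3ccccc3)cc2O1 | intermediate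
13 | 5-(benzyloxy)-4-[5,7-bis(benzyloxy)-2,2-dimethylchroman-6-yl]-8,8-dimethyl-9,10-dihydro-2H,8H-pyrano[2,3-f]chromen-2-one (precursor of the key step) | O=C1C=C(c4c(OCc5ccccc5)c6CCC(C)(C)Oc6cc4OCc7ccccc7)c2c(OCc8ccccc8)cc3OC(C)(C)CCc3c2O1 | intermediate
14 | (4R)-5-(benzyloxy)-4-[5,7-bis(benzyloxy)-2,2-dimethylchroman-6-yl]-8,8-dimethyl-3,4,9,10-tetrahydro-2H,8H-pyrano[2,3-f]chromen-2-one (product of the key step) | O=C1C[C@H](c4c(OCc5ccccc5)c6CCC(C)(C)Oc6cc4OCc7ccccc7)c2c(OCc8ccccc8)cc3OC(C)(C)CCc3c2O1 | intermediate
15 | (4R)-5-(benzyloxy)-4-[5,7-bis(benzyloxy)-2,2-dimethylchroman-6-yl]-8,8-dimethyl-3,4,9,10-tetrahydro-2H,8H-pyrano[2,3-f]chromen-2-ol (both C2 epimers) | OC1C[C@H](c4c(OCc5ccccc5)c6CCC(C)(C)Oc6cc4OCc7ccccc7)c2c(OCc8ccccc8)cc3OC(C)(C)CCc3c2O1 | intermediate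
16 | 1-bromo-3-methylbutane | CC(C)CCBr | starting material
17 | (3-methylbutyl)triphenylphosphonium bromide | CC(C)CC[P+](c1ccccc1)(c1ccccc1)c1ccccc1.[Br-] | intermediate
18 | (3-methylbutylidene)triphenylphosphorane (formed in the flask, not isolated) | CC(C)CC=P(c1ccccc1)(c1ccccc1)c1ccccc1 | intermediate
19 | 7-(benzyloxy)-6-[(1S,3Z)-1-[5,7-bis(benzyloxy)-2,2-dimethylchroman-6-yl]-6-methylhept-3-en-1-yl]-2,2-dimethylchroman-5-ol (present as its potassium phenoxide, not isolated) | CC(C)C/C=C\C[C@H](c1c(OCc2ccccc2)c2CCC(C)(C)Oc2cc1OCc1ccccc1)c1c(OCc2ccccc2)cc2OC(C)(C)CCc2c1O | intermediate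
20 | 7-(benzyloxy)-6-[(1R,3Z)-1-[5,7-bis(benzyloxy)-2,2-dimethylchroman-6-yl]-6-methylhept-3-en-1-yl]-2,2-dimethylchroman-5-yl acetate | CC(C)C/C=C\C[C@H](c1c(OCc2ccccc2)c2CCC(C)(C)Oc2cc1OCc1ccccc1)c1c(OCc2ccccc2)cc2OC(C)(C)CCc2c1OC(C)=O | intermediate
21 | 7-(benzyloxy)-6-[(1R)-1-[5,7-bis(benzyloxy)-2,2-dimethylchroman-6-yl]-6-methylheptyl]-2,2-dimethylchroman-5-yl acetate | CC(C)CCCC[C@H](c1c(OCc2ccccc2)c2CCC(C)(C)Oc2cc1OCc1ccccc1)c1c(OCc2ccccc2)cc2OC(C)(C)CCc2c1OC(C)=O | intermediate
22 | 7-(benzyloxy)-6-[(1S)-1-[5,7-bis(benzyloxy)-2,2-dimethyl-8-(2-methylpropanoyl)chroman-6-yl]-6-methylheptyl]-2,2-dimethylchroman-5-yl acetate | CC(C)CCCC[C@H](c1c(OCc2ccccc2)c2CCC(C)(C)Oc2c(C(=O)C(C)C)c1OCc1ccccc1)c1c(OCc2ccccc2)cc2OC(C)(C)CCc2c1OC(C)=O | intermediate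
23 | 1-[5,7-bis(benzyloxy)-6-[(1S)-1-[7-(benzyloxy)-5-hydroxy-2,2-dimethylchroman-6-yl]-6-methylheptyl]-2,2-dimethylchroman-8-yl]-2-methylpropan-1-one (present as its sodium phenoxide, not isolated) | CC(C)CCCC[C@H](c1c(OCc2ccccc2)c2CCC(C)(C)Oc2c(C(=O)C(C)C)c1OCc1ccccc1)c1c(OCc2ccccc2)cc2OC(C)(C)CCc2c1O | intermediate
24 | 1-[5,7-bis(benzyloxy)-6-[(1S)-1-[5,7-bis(benzyloxy)-2,2-dimethylchroman-6-yl]-6-methylheptyl]-2,2-dimethylchroman-8-yl]-2-methylpropan-1-one | CC(C)CCCC[C@H](c1c(OCc2ccccc2)c2CCC(C)(C)Oc2c(C(=O)C(C)C)c1OCc1ccccc1)c1c(OCc2ccccc2)cc2OC(C)(C)CCc2c1OCc1ccccc1 | intermediate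
25 | (R)-2-methylbutanoic acid | CC[C@@H](C)C(=O)O | starting material
26 | (2R)-2-methylbutanoic trifluoroacetic anhydride (formed in the flask, not isolated) | CC[C@@H](C)C(=O)OC(=O)C(F)(F)F | intermediate
27 | (2R)-1-[5,7-bis(benzyloxy)-6-[(1R)-1-[5,7-bis(benzyloxy)-2,2-dimethyl-8-(2-methylpropanoyl)chroman-6-yl]-6-methylheptyl]-2,2-dimethylchroman-8-yl]-2-methylbutan-1-one | CC[C@@H](C)C(=O)c1c(OCc5ccccc5)c([C@H](CCCCC(C)C)c2c(OCc6ccccc6)c3c(c(C(=O)C(C)C)c2OCc7ccccc7)OC(C)(C)CC3)c(OCc8ccccc8)c4c1OC(C)(C)CC4 | intermediate
28 | (2R)-1-[6-[(1R)-1-[5,7-dihydroxy-2,2-dimethyl-8-(2-methylpropanoyl)chroman-6-yl]-6-methylheptyl]-5,7-dihydroxy-2,2-dimethylchroman-8-yl]-2-methylbutan-1-one (CNP0287681.1) | CC[C@@H](C)C(=O)c1c(O)c([C@H](CCCCC(C)C)c2c(O)c3c(c(C(=O)C(C)C)c2O)OC(C)(C)CC3)c(O)c2c1OC(C)(C)CC2 | target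

## Step count and least certain steps

Total number of steps: 18. Longest linear sequence: 17 (steps 1–11 and 13–18; step 12 is a one-step side branch, and 6 is used twice, in steps 4 and 8).

Step 10 (key step). The most likely failure is slow or incomplete hydride delivery, because C4 is flanked by three ortho benzyloxy groups and the ligand is very bulky; the second risk is imperfect face selection on so crowded a substrate. The fallback sets out from 13 and comes back at 14. Conjugate reduction would use a smaller achiral copper hydride (Cu(OAc)2, 1,2-bis(diphenylphosphino)benzene, polymethylhydrosiloxane, t-BuOH) and give the racemic lactone, that is 14 together with its enantiomer (4S)-5-(benzyloxy)-4-[5,7-bis(benzyloxy)-2,2-dimethylchroman-6-yl]-8,8-dimethyl-3,4,9,10-tetrahydro-2H,8H-pyrano[2,3-f]chromen-2-one F1. The two would be separated by preparative chromatography on a chiral stationary phase and 14 carried on. Enantiocontrol then comes from resolution and not from the catalyst.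

Step 9. The most likely failure is diversion of the gold-activated alkyne, either by attack of an ortho benzyloxy oxygen of ring B (cyclisation with benzyl transfer) or by steric retardation of C–C bond formation at the hindered C6 of ring A. The fallback sets out from 8 and 6 and comes back at 13. Aldol addition of the lithium enolate of ethyl acetate (LiN(i-Pr)2, THF, −78 °C) to 8 would give ethyl 3-[5,7-bis(benzyloxy)-2,2-dimethylchroman-6-yl]-3-hydroxypropanoate F2. Oxidation with Dess–Martin periodinane would give ethyl 3-[5,7-bis(benzyloxy)-2,2-dimethylchroman-6-yl]-3-oxopropanoate F3. Pechmann condensation of F3 with 6 (Sc(OTf)3, toluene, 80 °C) would then close the coumarin 13 through a carbonyl electrophile in place of an alkyne.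

Step 15. The most likely failure is incomplete site selection (some acylation at C8 of ring A), or acid-promoted loss or migration of benzyl groups and protolytic cleavage at the methine. The fallback sets out from 21 and comes back at 24. Bromination with N-bromosuccinimide (MeCN, −20 °C) discriminates between the rings more sharply than acylation and needs no acid; it would give 7-(benzyloxy)-6-[(1S)-1-[5,7-bis(benzyloxy)-8-bromo-2,2-dimethylchroman-6-yl]-6-methylheptyl]-2,2-dimethylchroman-5-yl acetate F4. Methanolysis and benzylation as in step 16 would give 5,7-bis(benzyloxy)-6-[(1S)-1-[5,7-bis(benzyloxy)-2,2-dimethylchroman-6-yl]-6-methylheptyl]-8-bromo-2,2-dimethylchroman F5. Bromine–lithium exchange (n-BuLi, THF, −78 °C) would give [5,7-bis(benzyloxy)-6-[(1S)-1-[5,7-bis(benzyloxy)-2,2-dimethylchroman-6-yl]-6-methylheptyl]-2,2-dimethylchroman-8-yl]lithium F6, which N-methoxy-N-methyl-2-methylpropanamide would acylate to 24.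

Step 17. The most likely failure is partial loss of configuration at the acyl α-carbon (ketene or enol formation from the mixed anhydride or the acylium ion), or acid cleavage at the methine now that ring A is at its most electron-rich. The fallback sets out from 24 and comes back at 27, and takes the stereocentre from a boron reagent and not from 25. Vilsmeier formylation (POCl3, DMF, 0 °C → rt) at C8 of ring A would give 5,7-bis(benzyloxy)-6-[(1S)-1-[5,7-bis(benzyloxy)-2,2-dimethyl-8-(2-methylpropanoyl)chroman-6-yl]-6-methylheptyl]-2,2-dimethylchroman-8-carbaldehyde F7. Reagent-controlled crotylboration with (E)-crotyl-B(Ipc)2 (antipode chosen so that the methyl-bearing carbon is R) would give 1-[5,7-bis(benzyloxy)-6-[(1S)-1-[5,7-bis(benzyloxy)-8-[(1R,2R)-1-hydroxy-2-methylbut-3-en-1-yl]-2,2-dimethylchroman-6-yl]-6-methylheptyl]-2,2-dimethylchroman-8-yl]-2-methylpropan-1-one F8. Saturation of the vinyl group (H2, RhCl(PPh3)3) would give 1-[5,7-bis(benzyloxy)-6-[(1S)-1-[5,7-bis(benzyloxy)-8-[(1R,2R)-1-hydroxy-2-methylbutyl]-2,2-dimethylchroman-6-yl]-6-methylheptyl]-2,2-dimethylchroman-8-yl]-2-methylpropan-1-one F9. Buffered Dess–Martin oxidation of the carbinol would then give 27 without touching the α-centre.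

## Further compounds

F1 | step 10 | (4S)-5-(benzyloxy)-4-[5,7-bis(benzyloxy)-2,2-dimethylchroman-6-yl]-8,8-dimethyl-3,4,9,10-tetrahydro-2H,8H-pyrano[2,3-f]chromen-2-one | O=C1C[C@@H](c4c(OCc5ccccc5)c6CCC(C)(C)Oc6cc4OCc7ccccc7)c2c(OCc8ccccc8)cc3OC(C)(C)CCc3c2O1
F2 | step 9 | ethyl 3-[5,7-bis(benzyloxy)-2,2-dimethylchroman-6-yl]-3-hydroxypropanoate (racemic) | CCOC(=O)CC(O)c1c(OCc2ccccc2)cc2OC(C)(C)CCc2c1OCc1ccccc1
F3 | step 9 | ethyl 3-[5,7-bis(benzyloxy)-2,2-dimethylchroman-6-yl]-3-oxopropanoate | CCOC(=O)CC(=O)c1c(OCc2ccccc2)cc2OC(C)(C)CCc2c1OCc1ccccc1
F4 | step 15 | 7-(benzyloxy)-6-[(1S)-1-[5,7-bis(benzyloxy)-8-bromo-2,2-dimethylchroman-6-yl]-6-methylheptyl]-2,2-dimethylchroman-5-yl acetate | CC(C)CCCC[C@H](c1c(OCc2ccccc2)c2CCC(C)(C)Oc2c(Br)c1OCc1ccccc1)c1c(OCc2ccccc2)cc2OC(C)(C)CCc2c1OC(C)=O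
F5 | step 15 | 5,7-bis(benzyloxy)-6-[(1S)-1-[5,7-bis(benzyloxy)-2,2-dimethylchroman-6-yl]-6-methylheptyl]-8-bromo-2,2-dimethylchroman | CC(C)CCCC[C@H](c1c(OCc2ccccc2)c2CCC(C)(C)Oc2c(Br)c1OCc1ccccc1)c1c(OCc2ccccc2)cc2OC(C)(C)CCc2c1OCc1ccccc1
F6 | step 15 | [5,7-bis(benzyloxy)-6-[(1S)-1-[5,7-bis(benzyloxy)-2,2-dimethylchroman-6-yl]-6-methylheptyl]-2,2-dimethylchroman-8-yl]lithium | CC(C)CCCC[C@H](c1c(OCc2ccccc2)c2CCC(C)(C)Oc2c([Li])c1OCc1ccccc1)c1c(OCc2ccccc2)cc2OC(C)(C)CCc2c1OCc1ccccc1
F7 | step 17 | 5,7-bis(benzyloxy)-6-[(1S)-1-[5,7-bis(benzyloxy)-2,2-dimethyl-8-(2-methylpropanoyl)chroman-6-yl]-6-methylheptyl]-2,2-dimethylchroman-8-carbaldehyde | O=Cc1c(OCc5ccccc5)c([C@H](CCCCC(C)C)c2c(OCc6ccccc6)c3c(c(C(=O)C(C)C)c2OCc7ccccc7)OC(C)(C)CC3)c(OCc8ccccc8)c4c1OC(C)(C)CC4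
F8 | step 17 | 1-[5,7-bis(benzyloxy)-6-[(1S)-1-[5,7-bis(benzyloxy)-8-[(1R,2R)-1-hydroxy-2-methylbut-3-en-1-yl]-2,2-dimethylchroman-6-yl]-6-methylheptyl]-2,2-dimethylchroman-8-yl]-2-methylpropan-1-one | C=C[C@@H](C)[C@@H](O)c1c(OCc5ccccc5)c([C@H](CCCCC(C)C)c2c(OCc6ccccc6)c3c(c(C(=O)C(C)C)c2OCc7ccccc7)OC(C)(C)CC3)c(OCc8ccccc8)c4c1OC(C)(C)CC4
F9 | step 17 | 1-[5,7-bis(benzyloxy)-6-[(1S)-1-[5,7-bis(benzyloxy)-8-[(1R,2R)-1-hydroxy-2-methylbutyl]-2,2-dimethylchroman-6-yl]-6-methylheptyl]-2,2-dimethylchroman-8-yl]-2-methylpropan-1-one | CC[C@@H](C)[C@@H](O)c1c(OCc5ccccc5)c([C@H](CCCCC(C)C)c2c(OCc6ccccc6)c3c(c(C(=O)C(C)C)c2OCc7ccccc7)OC(C)(C)CC3)c(OCc8ccccc8)c4c1OC(C)(C)CC4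
A1 | alternative 1 | 6-[(1R,2E)-1-[5,7-dihydroxy-2,2-dimethyl-8-(2-methylpropanoyl)chroman-6-yl]-6-methylhept-2-en-1-yl]-2,2-dimethyl-8-[(2R)-2-methylbutanoyl]chroman-5,7-diyl diacetate | CC[C@@H](C)C(=O)c1c(OC(C)=O)c([C@H](/C=C/CCC(C)C)c2c(O)c3c(c(C(=O)C(C)C)c2O)OC(C)(C)CC3)c(OC(C)=O)c2c1OC(C)(C)CC2
A2 | alternative 1 | 6-[(1E,3S)-3-[[7-hydroxy-2,2-dimethyl-8-(2-methylpropanoyl)chroman-5-yl]oxy]-6-methylhept-1-en-1-yl]-2,2-dimethyl-8-[(2R)-2-methylbutanoyl]chroman-5,7-diyl diacetate | CC(C)CC[C@H](Oc1cc(O)c(C(=O)C(C)C)c2OC(C)(C)CCc12)/C=C/c1c(OC(C)=O)c(C(=O)[C@H](C)CC)c2OC(C)(C)CCc2c1OC(C)=O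
A3 | alternative 2 | 5,7-bis(benzyloxy)-6-[(1S)-1-[7-hydroxy-2,2-dimethyl-5-[(triisopropylsilyl)oxy]chroman-6-yl]-6-methylheptyl]-2,2-dimethylchroman | c1c(OCc3ccccc3)c([C@H](CCCCC(C)C)c3c(O[Si](C(C)C)(C(C)C)C(C)C)c4c(cc3O)OC(C)(C)CC4)c(OCc3ccccc3)c2c1OC(C)(C)CC2
A4 | alternative 2 | [[(3R)-3-[5,7-bis(benzyloxy)-2,2-dimethylchroman-6-yl]-8-methylnon-1-yn-1-yl]oxy]triisopropylsilane | c1c(OCc3ccccc3)c([C@H](CCCCC(C)C)C#CO[Si](C(C)C)(C(C)C)C(C)C)c(OCc3ccccc3)c2c1OC(C)(C)CC2
A5 | alternative 2 | 3,3-dimethyl-2-oxabicyclo[4.2.0]oct-1(6)-en-7-one | O=C1CC2=C1CCC(C)(C)O2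
A6 | alternative 3 | 6-[(1R)-1-(5,7-dihydroxy-2,2-dimethylchroman-6-yl)-6-methylheptyl]-5-hydroxy-2,2-dimethylchroman-7-yl (2R)-2-methylbutanoate | c1c(OC(=O)[C@H](C)CC)c([C@H](CCCCC(C)C)c2c(O)c3c(cc2O)OC(C)(C)CC3)c(O)c2c1OC(C)(C)CC2
A7 | alternative 3 | 6,6'-(6-methylheptane-1,1-diyl)bis(2,2-dimethylchroman-5,7-diol) | CC(C)CCCCC(c1c(O)cc2OC(C)(C)CCc2c1O)c1c(O)cc2OC(C)(C)CCc2c1O
A8 | alternative 3 | (2R)-2-methylbutanoic anhydride | CC[C@@H](C)C(=O)OC(=O)[C@H](C)CC
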